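I wanted to know how far this flask goes, and what handedness its product has at 25 h and at 10 d.

in all of them: left-handed substrate 0.10 M; right-handed substrate 0.10 M; precatalyst 10 mM

| flask | partner | remark | time |
|---|---|---|---|
| teal | 0.040 M (fed, over 5.0 h) | run made earlier |  |
| green | 0.16 M (fed, over 5.0 h) | run made earlier |  |
| flask | 0.0800 M (fed, over 5.0 h) |  | 10 d |

| run | time / d | left-handed product / % | right-handed product / % |
|---|---|---|---|
| teal | 0.500 | 3.8 | 1.9 |
| teal | 1.67 | 7.3 | 5.8 |
| teal | 3.00 | 7.3 | 7.6 |
| teal | 4.00 | 6.8 | 6.3 |
| teal | 6.00 | 7.9 | 8.3 |
| green | 1.25 | 27.3 | 21.8 |
| green | 2.50 | 31.0 | 28.5 |
| green | 4.00 | 33.3 | 32.5 |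
| green | 5.00 | 33.9 | 34.3 |
| green | 6.00 | 34.4 | 34.1 |

(scatter of a reading: 0.5 percentage points)

- catalyst is single-handed; left-handed substrate and right-handed substrate are mirror images of each other, charged as a racemate, each of them at the stated concentration
- the numbers in the tables scatter with a standard deviation of 0.5 percentage points
- steps that have been proposed: partner + catalyst + left-handed substrate -> catalyst + left-handed product; partner + catalyst + right-handed substrate -> catalyst + right-handed product; partner + precatalyst -> catalyst + spent reagent; left-handed product <-> right-handed product; 2 catalyst <-> resting dimer
- an excess is the difference of the two amounts in percent of their sum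
- an excess is below zero if the other one leads

- excess of left-handed product over right-handed product in the product at 25 h
- excess of left-handed product over right-handed product in the product at 10 d
- part of the left-handed substrate and right-handed substrate charged together that has reacted at 10 d

The partner charge, less the one partner each precatalyst takes on activation, over the two substrates together, gave 35.0 %: this was the partner budget, the conversion at which the partner is used up. The partner was the limiting reagent in this flask, since its net charge was less than the two substrates.

In the first instants the feed mattered little. It ended after 5.0 h, sooner than the first teal reading at 0.500 d, and by then teal had made 5.70 % of product against its budget of 15.0 %. So in teal partner stood waiting for the catalyst. The left-handed product led there, with a read excess of 33.3 %.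

In the middle I treated the partner as pseudo-first-order, so that integrating its rate makes the gap to the budget shrink exponentially. Teal read a gap half-life of 0.511 d. Green, with its budget of 75.0 %, read 1.84 d, longer than the half-life read in teal. The excess was falling meanwhile: green read 11.2 % at 1.25 d, so I placed the flask at 25 h between the two read excesses.

For the end I took green's slower half-life, which left this flask a gap of 0.81 percentage points at 10 d, just short of the budget. The last readings stood at 7.9 % against 8.3 % in teal and 34.4 % against 34.1 % in green, with a scatter of 0.5 points, so I expected an even product.

The forecast gave 18 % (12 % to 25 %), 0 % (−1.5 % to 1.5 %) and 34.5 % (32 % to 36 %): “The flask should therefore stop near (80−10)/200 = 35%, reached well before 10 d.”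

    partner + catalyst + left-handed substrate → catalyst + left-handed product (k = 98.2 M⁻² h⁻¹)
    partner + catalyst + right-handed substrate → catalyst + right-handed product (k = 36.5 M⁻² h⁻¹)
    partner + precatalyst → catalyst + spent reagent (k = 2.75 M⁻¹ h⁻¹)
    left-handed product ⇌ right-handed product (k = 0.0296 h⁻¹)
    2 catalyst ⇌ resting dimer (K = 403 M⁻¹, k = 5.96 M⁻¹ h⁻¹)

The flask gave 18.8 %, 0.0253 % and 35.0 %, against its budget of 35.0 %. At 10 d, with 0.12 % of the partner left, the flask held 52 % of its left-handed substrate, less than the 78 % of its right-handed substrate, and the excess of right-handed substrate in what was left stood at 20.4 %, while the excess in the product stood at 0.0253 %, the two products relaxing into each other with a half-life of 0.488 d, short against that time. The neighbour flask with 0.14 M of partner has a budget of 65.0 %, which its 1.7 % of partner left brings down to 63.8 %, and it reacted 63.8 % by 10 d.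

The data stem from a simulated flask for an exercise; scatter was added.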